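**Plan**

1. Numbering is that of germacrane: ring C1–C10, C11 the furanone α-carbon, C12 the lactone carbonyl, C13 the acetoxymethyl carbon. The retrosynthesis cuts the epoxide oxygen (C1/C10) back to the E-alkene; then C7=C11 together with C13–OAc, back to a 2-phosphonoacrylate ester of the C6-hydroxy C7-ketone plus acetate; then C8–C9 of the ten-membered ring (β-keto ester enolate and allylic chloride); then C1=C10 (cross-metathesis), C2–C3 (allylboration) and C4=C5 (Wittig).
2. Enabling feature: in the furanone ring (O–C12–C11=C7–C6) the ring oxygen on C6 is vicinal to C7, so C6/C7 is an acyloin whose oxygen can carry the C11–C12 unit as an ester. The acetoxy group on C13 sits β to C12, exactly where a nucleophile lands on an acrylate. Acetate, a 2-phosphonoacrylate and the C7 ketone can therefore give C13–O and C7=C11 in one event.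
3. Forward order: linear chain from (R)-solketal, ten-membered carbocycle first (C8–C9), butenolide second (C7=C11), epoxide last.
4. Stereochemistry: C6 from (R)-solketal; C3 by reagent-controlled Brown allylboration; both E-alkenes by thermodynamically controlled Wittig olefination and cross-metathesis; the 1R,10R epoxide by peripheral attack on the macrocycle.

Key step: step 16

Remark: 2-(diethoxyphosphoryl)prop-2-enoic acid (23) is taken as a catalogue reagent; positions named in the Why lines use the germacrane numbering given above.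

**Route**

Step 1
Reactants: 1 [(4R)-2,2-dimethyl-1,3-dioxolan-4-yl]methanol ((R)-solketal); 2 2-(triphenylphosphoranylidene)propanal
Product: 4 (2E)-3-[(4R)-2,2-dimethyl-1,3-dioxolan-4-yl]-2-methylprop-2-enal, via (S)-glyceraldehyde acetonide 3 (not isolated)
Conditions: (COCl)2, DMSO, CH2Cl2, −78 °C; Et3N, −78 to 0 °C; then 2, CH2Cl2, 0 to 40 °C
Reagents that add atoms: none
Why: Swern oxidation gives the configurationally labile aldehyde 3, which is trapped in the same flask by the formyl-stabilised ylide in a Wittig reaction that should give the E-trisubstituted enal, the stereocentre of 1 being carried over unchanged as C6 of the target.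

Step 2
Reactants: 4 (2E)-3-[(4R)-2,2-dimethyl-1,3-dioxolan-4-yl]-2-methylprop-2-enal
Product: 6 (1E,3S)-1-[(4R)-2,2-dimethyl-1,3-dioxolan-4-yl]-2-methylhexa-1,5-dien-3-ol, via diisopinocampheylborinate 5 (not isolated)
Conditions: (−)-Ipc2BOMe, allylMgBr, Et2O, 0 °C; then 4, −78 °C; then NaOH, H2O2, 0 °C to rt
Reagents that add atoms: allylmagnesium bromide, C=CC[Mg]Br; (−)-B-methoxydiisopinocampheylborane, COB([C@H]1[C@H](C)[C@H]2C[C@@H](C1)C2(C)C)[C@H]1[C@H](C)[C@H]2C[C@@H](C1)C2(C)C (its atoms stay only in 5)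
Why: Brown allylboration, in which the B-allyl reagent of the (+)-α-pinene series should add through a closed chair transition state to the Si face of the α-methyl enal under reagent control and so set the 3S carbinol centre, the borinate 5 being cleaved by the oxidative work-up.

Step 3
Reactants: 6 (1E,3S)-1-[(4R)-2,2-dimethyl-1,3-dioxolan-4-yl]-2-methylhexa-1,5-dien-3-ol
Product: 7 (1E,3S)-1-[(4R)-2,2-dimethyl-1,3-dioxolan-4-yl]-2-methylhexa-1,5-dien-3-yl acetate
Conditions: Ac2O, pyridine, DMAP (cat.), CH2Cl2, 0 °C to rt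
Reagents that add atoms: acetic anhydride, CC(=O)OC(C)=O
Why: Standard DMAP-catalysed acetylation of the secondary allylic alcohol, which installs the C3 acetate of the target at once and lets it serve as the protecting group for the rest of the route.

Step 4
Reactants: 7 (1E,3S)-1-[(4R)-2,2-dimethyl-1,3-dioxolan-4-yl]-2-methylhexa-1,5-dien-3-yl acetate; 8 2-methylprop-2-enal (methacrolein)
Product: 9 (1E,3S,5E)-1-[(4R)-2,2-dimethyl-1,3-dioxolan-4-yl]-2,6-dimethyl-7-oxohepta-1,5-dien-3-yl acetate
Conditions: second-generation Grubbs catalyst (5 mol%), 8 (excess), CH2Cl2, 40 °C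
Reagents that add atoms: none
Why: Olefin cross-metathesis between the terminal alkene and methacrolein, which should give the trisubstituted enal with the strong E preference usual for this pairing while the hindered trisubstituted C4=C5 alkene stays untouched, so that the E geometry of the later C1=C10 alkene is set and C9, C10 and its methyl group are brought in.

Step 5
Reactants: 9 (1E,3S,5E)-1-[(4R)-2,2-dimethyl-1,3-dioxolan-4-yl]-2,6-dimethyl-7-oxohepta-1,5-dien-3-yl acetate
Product: 10 (1E,3S,5E)-1-[(4R)-2,2-dimethyl-1,3-dioxolan-4-yl]-7-hydroxy-2,6-dimethylhepta-1,5-dien-3-yl acetate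
Conditions: NaBH4, CeCl3·7H2O, MeOH, −20 °C
Reagents that add atoms: none
Why: Luche reduction, a clean 1,2-reduction of the enal to the E-allylic alcohol that leaves the acetate and the acetonide alone.

Step 6
Reactants: 10 (1E,3S,5E)-1-[(4R)-2,2-dimethyl-1,3-dioxolan-4-yl]-7-hydroxy-2,6-dimethylhepta-1,5-dien-3-yl acetate
Product: 12 (1E,3S,5E)-7-chloro-1-[(4R)-2,2-dimethyl-1,3-dioxolan-4-yl]-2,6-dimethylhepta-1,5-dien-3-yl acetate, via allylic mesylate 11 (not isolated)
Conditions: MsCl, 2,4,6-collidine, LiCl, DMF, 0 °C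
Reagents that add atoms: methanesulfonyl chloride, CS(=O)(=O)Cl (its atoms stay only in 11); lithium chloride, [Li+].[Cl-]
Why: Mesylation followed by chloride displacement in an SN2 reaction under buffered, non-ionising conditions should give the primary allylic chloride without allylic transposition or loss of the E geometry.

Step 7
Reactants: 12 (1E,3S,5E)-7-chloro-1-[(4R)-2,2-dimethyl-1,3-dioxolan-4-yl]-2,6-dimethylhepta-1,5-dien-3-yl acetate
Product: 13 (2R,3E,5S,7E)-9-chloro-1,2-dihydroxy-4,8-dimethylnona-3,7-dien-5-yl acetate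
Conditions: AcOH/H2O (4:1), 25 °C
Reagents that add atoms: none
Why: Mild aqueous acetic acid hydrolyses the terminal acetonide while the acetate and the primary allylic chloride, which ionises only slowly, are expected to survive.

Step 8
Reactants: 13 (2R,3E,5S,7E)-9-chloro-1,2-dihydroxy-4,8-dimethylnona-3,7-dien-5-yl acetate
Product: 14 (2R,3E,5S,7E)-9-chloro-4,8-dimethyl-1,2-bis(triethylsilyloxy)nona-3,7-dien-5-yl acetate
Conditions: Et3SiOTf, 2,6-lutidine, CH2Cl2, −78 °C
Reagents that add atoms: triethylsilyl trifluoromethanesulfonate, CC[Si](CC)(CC)OS(=O)(=O)C(F)(F)F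
Why: Silylation of both hydroxyl groups with the silyl triflate and a hindered, non-nucleophilic base that does not attack the allylic chloride.

Step 9
Reactants: 14 (2R,3E,5S,7E)-9-chloro-4,8-dimethyl-1,2-bis(triethylsilyloxy)nona-3,7-dien-5-yl acetate
Product: 15 (2R,3E,5S,7E)-9-chloro-4,8-dimethyl-1-oxo-2-(triethylsilyloxy)nona-3,7-dien-5-yl acetate
Conditions: (COCl)2, DMSO, CH2Cl2, −78 to −40 °C; then Et3N, −78 to 0 °C
Reagents that add atoms: none
Why: Under Swern conditions a primary triethylsilyl ether is cleaved and oxidised to the aldehyde while a secondary one is kept, a known selective oxidation that avoids a separate deprotection and should leave the α-silyloxy centre C6 intact at low temperature.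

Step 10
Reactants: 15 (2R,3E,5S,7E)-9-chloro-4,8-dimethyl-1-oxo-2-(triethylsilyloxy)nona-3,7-dien-5-yl acetate; 16 prop-2-enyl bromoacetate (allyl bromoacetate)
Product: 17 prop-2-enyl (4R,5E,7S,9E)-7-acetoxy-11-chloro-3-hydroxy-6,10-dimethyl-4-(triethylsilyloxy)undeca-5,9-dienoate (both C3 epimers)
Conditions: 16, Zn, THF, 25 °C (reagent decanted from excess Zn); then 15, THF, 0 °C; AcOH quench
Reagents that add atoms: none
Why: Reformatsky addition of the preformed zinc enolate, which is nucleophilic enough for the aldehyde but too weakly basic to enolise C6 or to touch the acetate and the allylic chloride, the new carbinol centre being of no consequence because it is oxidised in step 11.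

Step 11
Reactants: 17 prop-2-enyl (4R,5E,7S,9E)-7-acetoxy-11-chloro-3-hydroxy-6,10-dimethyl-4-(triethylsilyloxy)undeca-5,9-dienoate
Product: 18 prop-2-enyl (4R,5E,7S,9E)-7-acetoxy-11-chloro-6,10-dimethyl-3-oxo-4-(triethylsilyloxy)undeca-5,9-dienoate
Conditions: Dess–Martin periodinane, CH2Cl2, 0 °C to rt
Reagents that add atoms: none
Why: Dess–Martin oxidation of the β-hydroxy ester to the β-keto ester under neutral conditions that spare the silyl ether and the allylic chloride.

Step 12
Reactants: 18 prop-2-enyl (4R,5E,7S,9E)-7-acetoxy-11-chloro-6,10-dimethyl-3-oxo-4-(triethylsilyloxy)undeca-5,9-dienoate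
Product: 19 prop-2-enyl (3E,6S,7E,9R)-6-acetoxy-3,7-dimethyl-10-oxo-9-(triethylsilyloxy)cyclodeca-3,7-diene-1-carboxylate (both C1 epimers)
Conditions: Cs2CO3, NaI (cat.), MeCN, high dilution (slow addition), 50 °C
Reagents that add atoms: none
Why: Intramolecular SN2 C-alkylation of the caesium enolate of the β-keto ester by the primary allylic halide under high dilution, the classical stabilised-carbanion/allylic-halide closure of E,E-germacradiene rings, in which both E-alkenes are already in place, the doubly activated C8–H is the only proton removed so that C6 is not enolised, and the C8 epimers converge in step 13.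

Step 13
Reactants: 19 prop-2-enyl (3E,6S,7E,9R)-6-acetoxy-3,7-dimethyl-10-oxo-9-(triethylsilyloxy)cyclodeca-3,7-diene-1-carboxylate
Product: 21 (2R,3E,5S,7E)-5-acetoxy-4,8-dimethyl-2-(triethylsilyloxy)cyclodeca-3,7-dien-1-one, via β-keto acid 20 (not isolated)
Conditions: Pd(PPh3)4 (5 mol%), morpholine, THF, 25 °C
Reagents that add atoms: none
Why: Zerovalent palladium ionises the allyl ester, morpholine traps the allyl group and the β-keto acid 20 loses CO2 at room temperature (Tsuji-type deallylation–decarboxylation), while the hindered secondary allylic acetate at C3 ionises far more slowly.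

Step 14
Reactants: 21 (2R,3E,5S,7E)-5-acetoxy-4,8-dimethyl-2-(triethylsilyloxy)cyclodeca-3,7-dien-1-one
Product: 22 (2R,3E,5S,7E)-5-acetoxy-2-hydroxy-4,8-dimethylcyclodeca-3,7-dien-1-one
Conditions: HF·pyridine, pyridine, THF, 0 °C
Reagents that add atoms: none
Why: Pyridine-buffered HF removes the triethylsilyl group without the strong acid that would trigger transannular cyclisation of the 1(10),4-diene and without the base that would isomerise the acyloin.

Step 15
Reactants: 22 (2R,3E,5S,7E)-5-acetoxy-2-hydroxy-4,8-dimethylcyclodeca-3,7-dien-1-one; 23 2-(diethoxyphosphoryl)prop-2-enoic acid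
Product: 24 (1R,2E,4S,6E)-4-acetoxy-3,7-dimethyl-10-oxocyclodeca-2,6-dien-1-yl 2-(diethoxyphosphoryl)prop-2-enoate
Conditions: 23, DCC, DMAP (cat.), CH2Cl2, −20 to 0 °C
Reagents that add atoms: none
Why: Steglich esterification of the secondary hydroxyl with the phosphonoacrylic acid at low temperature, which should attach the activated acrylate to O6 without epimerising C6 and gives the tether that later becomes the lactone.

Step 16
Reactants: 24 (1R,2E,4S,6E)-4-acetoxy-3,7-dimethyl-10-oxocyclodeca-2,6-dien-1-yl 2-(diethoxyphosphoryl)prop-2-enoate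
Product: 26 [(6E,9S,10E,11aR)-9-acetoxy-6,10-dimethyl-2-oxo-2,4,5,8,9,11a-hexahydrocyclodeca[b]furan-3-yl]methyl acetate, via phosphonate carbanion 25 (not isolated)
Conditions: Bu4NOAc (1.1 equiv), THF, −20 to 0 °C
Reagents that add atoms: tetrabutylammonium acetate, CC(=O)[O-].CCCC[N+](CCCC)(CCCC)CCCC
Why: Proposed new method: acetate should add in an oxa-Michael sense to C13 of the 2-phosphonoacrylate, the phosphonate- and ester-stabilised carbanion at C11 (25) then attacks the adjacent C7 ketone, and the resulting β-alkoxy phosphonate collapses through an oxaphosphetane with loss of diethyl phosphate to give the C7=C11 double bond, so that the phosphonate helper leaves in the event itself. The closest known reaction types are the nucleophile-triggered Horner–Wadsworth–Emmons olefination of 2-phosphonoacrylates (conjugate addition followed by olefination) and the intramolecular Horner–Wadsworth–Emmons butenolide annulation of phosphonoacetate esters of α-hydroxy ketones; a carboxylate as the trigger on such an ester is the untested part. The furanone ring closes by 5-exo-trig (enolexo) attack of C11 on the C7 carbonyl, with the ester on O6 as the tether that ends as the lactone. No new stereocentre remains, because C7 becomes sp2 and the transient C7 carbinol is consumed in the elimination. The step needs ring closure to outrun loss of acetate and needs C6 (allylic, α to the ketone before and γ to the lactone carbonyl after the event) to stay configurationally intact: loss of acetate only regenerates 24 whereas the olefination is irreversible, any 7-acetoxy-11(13)-ene isomer arising from an acetyl shift would be funnelled to 26 by acetate in an SN2' step, and the only base is weakly basic acetate, which is used in slight excess and is replaced by non-basic diethyl phosphate as the reaction proceeds.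

Step 17
Reactants: 26 [(6E,9S,10E,11aR)-9-acetoxy-6,10-dimethyl-2-oxo-2,4,5,8,9,11a-hexahydrocyclodeca[b]furan-3-yl]methyl acetate
Product: 27 (1R,3S,4E,6R,10R)-3,13-diacetoxy-1,10-epoxygermacra-4,7(11)-dien-12,6-olide
Conditions: mCPBA, CH2Cl2/aq. phosphate buffer (pH 8), 0 °C
Reagents that add atoms: 3-chloroperoxybenzoic acid, OOC(=O)c1cccc(Cl)c1
Why: Prilezhaev epoxidation, which should select the electron-rich trisubstituted C1=C10 alkene over C4=C5 (deactivated by two allylic acyloxy groups) and over the electron-poor butenolide alkene, and should attack the exposed outer face of the macrocycle to give the 1R,10R (1β,10α) epoxide, the course known for germacra-1(10),4-dienolides.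

**Compound list**

1 | [(4R)-2,2-dimethyl-1,3-dioxolan-4-yl]methanol ((R)-solketal) | OC[C@@H]1COC(C)(C)O1 | starting material
2 | 2-(triphenylphosphoranylidene)propanal | CC(C=O)=P(c1ccccc1)(c1ccccc1)c1ccccc1 | starting material
3 | (4S)-2,2-dimethyl-1,3-dioxolane-4-carbaldehyde ((S)-glyceraldehyde acetonide) | O=C[C@@H]1COC(C)(C)O1 | intermediate
4 | (2E)-3-[(4R)-2,2-dimethyl-1,3-dioxolan-4-yl]-2-methylprop-2-enal | O=C/C(C)=C/[C@@H]1COC(C)(C)O1 | intermediate
5 | (1E,3S)-1-[(4R)-2,2-dimethyl-1,3-dioxolan-4-yl]-2-methylhexa-1,5-dien-3-yl diisopinocampheylborinate | C=CC[C@H](OB([C@H]1[C@H](C)[C@H]2C[C@@H](C1)C2(C)C)[C@H]1[C@H](C)[C@H]2C[C@@H](C1)C2(C)C)/C(C)=C/[C@@H]1COC(C)(C)O1 | intermediate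
6 | (1E,3S)-1-[(4R)-2,2-dimethyl-1,3-dioxolan-4-yl]-2-methylhexa-1,5-dien-3-ol | C=CC[C@H](O)/C(C)=C/[C@@H]1COC(C)(C)O1 | intermediate
7 | (1E,3S)-1-[(4R)-2,2-dimethyl-1,3-dioxolan-4-yl]-2-methylhexa-1,5-dien-3-yl acetate | C=CC[C@H](OC(C)=O)/C(C)=C/[C@@H]1COC(C)(C)O1 | intermediate
8 | 2-methylprop-2-enal (methacrolein) | CC(=C)C=O | starting material
9 | (1E,3S,5E)-1-[(4R)-2,2-dimethyl-1,3-dioxolan-4-yl]-2,6-dimethyl-7-oxohepta-1,5-dien-3-yl acetate | O=C/C(C)=C/C[C@H](OC(C)=O)/C(C)=C/[C@@H]1COC(C)(C)O1 | intermediate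
10 | (1E,3S,5E)-1-[(4R)-2,2-dimethyl-1,3-dioxolan-4-yl]-7-hydroxy-2,6-dimethylhepta-1,5-dien-3-yl acetate | OC/C(C)=C/C[C@H](OC(C)=O)/C(C)=C/[C@@H]1COC(C)(C)O1 | intermediate
11 | (1E,3S,5E)-1-[(4R)-2,2-dimethyl-1,3-dioxolan-4-yl]-2,6-dimethyl-7-(methylsulfonyloxy)hepta-1,5-dien-3-yl acetate | CS(=O)(=O)OC/C(C)=C/C[C@H](OC(C)=O)/C(C)=C/[C@@H]1COC(C)(C)O1 | intermediate
12 | (1E,3S,5E)-7-chloro-1-[(4R)-2,2-dimethyl-1,3-dioxolan-4-yl]-2,6-dimethylhepta-1,5-dien-3-yl acetate | ClC/C(C)=C/C[C@H](OC(C)=O)/C(C)=C/[C@@H]1COC(C)(C)O1 | intermediate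
13 | (2R,3E,5S,7E)-9-chloro-1,2-dihydroxy-4,8-dimethylnona-3,7-dien-5-yl acetate | ClC/C(C)=C/C[C@H](OC(C)=O)/C(C)=C/[C@@H](O)CO | intermediate
14 | (2R,3E,5S,7E)-9-chloro-4,8-dimethyl-1,2-bis(triethylsilyloxy)nona-3,7-dien-5-yl acetate | ClC/C(C)=C/C[C@H](OC(C)=O)/C(C)=C/[C@@H](O[Si](CC)(CC)CC)CO[Si](CC)(CC)CC | intermediate
15 | (2R,3E,5S,7E)-9-chloro-4,8-dimethyl-1-oxo-2-(triethylsilyloxy)nona-3,7-dien-5-yl acetate | ClC/C(C)=C/C[C@H](OC(C)=O)/C(C)=C/[C@@H](O[Si](CC)(CC)CC)C=O | intermediate
16 | prop-2-enyl bromoacetate (allyl bromoacetate) | BrCC(=O)OCC=C | starting material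
17 | prop-2-enyl (4R,5E,7S,9E)-7-acetoxy-11-chloro-3-hydroxy-6,10-dimethyl-4-(triethylsilyloxy)undeca-5,9-dienoate (both C3 epimers) | ClC/C(C)=C/C[C@H](OC(C)=O)/C(C)=C/[C@@H](O[Si](CC)(CC)CC)C(O)CC(=O)OCC=C | intermediate
18 | prop-2-enyl (4R,5E,7S,9E)-7-acetoxy-11-chloro-6,10-dimethyl-3-oxo-4-(triethylsilyloxy)undeca-5,9-dienoate | ClC/C(C)=C/C[C@H](OC(C)=O)/C(C)=C/[C@@H](O[Si](CC)(CC)CC)C(=O)CC(=O)OCC=C | intermediate
19 | prop-2-enyl (3E,6S,7E,9R)-6-acetoxy-3,7-dimethyl-10-oxo-9-(triethylsilyloxy)cyclodeca-3,7-diene-1-carboxylate (both C1 epimers) | C=CCOC(=O)C1C/C(C)=C/C[C@H](OC(C)=O)/C(C)=C/[C@@H](O[Si](CC)(CC)CC)C1=O | intermediate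
20 | (3E,6S,7E,9R)-6-acetoxy-3,7-dimethyl-10-oxo-9-(triethylsilyloxy)cyclodeca-3,7-diene-1-carboxylic acid (both C1 epimers) | OC(=O)C1C/C(C)=C/C[C@H](OC(C)=O)/C(C)=C/[C@@H](O[Si](CC)(CC)CC)C1=O | intermediate
21 | (2R,3E,5S,7E)-5-acetoxy-4,8-dimethyl-2-(triethylsilyloxy)cyclodeca-3,7-dien-1-one | O=C1CC/C(C)=C/C[C@H](OC(C)=O)/C(C)=C/[C@H]1O[Si](CC)(CC)CC | intermediate
22 | (2R,3E,5S,7E)-5-acetoxy-2-hydroxy-4,8-dimethylcyclodeca-3,7-dien-1-one | O=C1CC/C(C)=C/C[C@H](OC(C)=O)/C(C)=C/[C@H]1O | intermediate
23 | 2-(diethoxyphosphoryl)prop-2-enoic acid | C=C(C(=O)O)P(=O)(OCC)OCC | starting material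
24 | (1R,2E,4S,6E)-4-acetoxy-3,7-dimethyl-10-oxocyclodeca-2,6-dien-1-yl 2-(diethoxyphosphoryl)prop-2-enoate | O=C1CC/C(C)=C/C[C@H](OC(C)=O)/C(C)=C/[C@H]1OC(=O)C(=C)P(=O)(OCC)OCC | intermediate
25 | tetrabutylammonium salt of the C11 carbanion of (1R,2E,4S,6E)-4-acetoxy-3,7-dimethyl-10-oxocyclodeca-2,6-dien-1-yl 3-acetoxy-2-(diethoxyphosphoryl)propanoate | O=C1CC/C(C)=C/C[C@H](OC(C)=O)/C(C)=C/[C@H]1OC(=O)[C-](COC(C)=O)P(=O)(OCC)OCC.CCCC[N+](CCCC)(CCCC)CCCC | intermediate
26 | [(6E,9S,10E,11aR)-9-acetoxy-6,10-dimethyl-2-oxo-2,4,5,8,9,11a-hexahydrocyclodeca[b]furan-3-yl]methyl acetate (3β,13-diacetoxygermacra-1(10)E,4E,7(11)-trien-12,6α-olide) | CC(=O)OCC1=C2CC/C(C)=C/C[C@H](OC(C)=O)/C(C)=C/[C@H]2OC1=O | intermediate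
27 | (1R,3S,4E,6R,10R)-3,13-diacetoxy-1,10-epoxygermacra-4,7(11)-dien-12,6-olide | CC(=O)OCC1=C2CC[C@@]3(C)O[C@@H]3C[C@H](OC(C)=O)/C(C)=C/[C@H]2OC1=O | target

**Totals and risks**

Total step count: 17. Longest linear sequence: 17 steps (from 1).

Steps most likely to fail:

1. Step 16 (key step). What may go wrong: reversible loss of acetate from the carbanion outrunning ring closure, so that the acrylate oligomerises, or deprotonation at C6 with loss of configuration. Fallback (known chemistry, ring-closing metathesis in place of the olefination): it sets out from 21. Wittig methylenation (Ph3P=CH2, THF, 0 °C) turns the C7 ketone into the exocyclic methylene silyl ether F1. HF·pyridine frees the C6 alcohol F2. DCC coupling with 2-(bromomethyl)acrylic acid gives the bromomethylacrylate F3. KOAc with 18-crown-6 replaces bromide by acetate to give the acetoxymethylacrylate F4. Ring-closing metathesis of the two 1,1-disubstituted alkenes with second-generation Hoveyda–Grubbs catalyst (toluene, 80 °C) closes the tetrasubstituted butenolide alkene and comes back to the route at 26.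

2. Step 12. What may go wrong: intermolecular alkylation (oligomerisation) or O-alkylation of the enolate competing with closure of the strained ten-membered ring. Fallback: it sets out from 15. Addition of LiCH2SO2Ph (THF, −78 °C) gives the β-hydroxy sulfone F5, and Dess–Martin oxidation gives the β-keto sulfone F6. A Tsuji–Trost cyclisation (Pd(PPh3)4, 1,2-bis(diphenylphosphino)ethane, K2CO3, THF, high dilution), in which the soft sulfone-stabilised carbanion attacks a π-allylpalladium complex at its primary terminus, gives the macrocyclic β-keto sulfone F7. Reductive desulfonylation with Al(Hg) returns to the route at 21.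

3. Step 17. What may go wrong: poor facial selectivity in the attack on C1=C10, or competing epoxidation at C4=C5. Fallback (reagent control before the butenolide is built): it sets out from 21. Shi epoxidation with the D-fructose-derived ketone (KHSO5, K2CO3 buffer, MeCN/H2O, 0 °C) gives the 1R,10R epoxy ketone F8. Bu4NF buffered with AcOH frees the epoxy acyloin F9, and DCC coupling with 23 gives the epoxy phosphonoacrylate F10. Bu4NOAc then triggers the cascade of step 16 through the epoxy carbanion F11 and comes back to the route at 27.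

**Further compounds**

F1 | step 16 | 7-methylidene analogue of 21 (C7=O replaced by C7=CH2) | C=C1CC/C(C)=C/C[C@H](OC(C)=O)/C(C)=C/[C@H]1O[Si](CC)(CC)CC
F2 | step 16 | 6-hydroxy-7-methylidene compound (F1 without the triethylsilyl group) | C=C1CC/C(C)=C/C[C@H](OC(C)=O)/C(C)=C/[C@H]1O
F3 | step 16 | 2-(bromomethyl)prop-2-enoate ester of F2 | C=C1CC/C(C)=C/C[C@H](OC(C)=O)/C(C)=C/[C@H]1OC(=O)C(=C)CBr
F4 | step 16 | 2-(acetoxymethyl)prop-2-enoate ester of F2 | C=C1CC/C(C)=C/C[C@H](OC(C)=O)/C(C)=C/[C@H]1OC(=O)C(=C)COC(C)=O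
F5 | step 12 | β-hydroxy sulfone from 15 (C7 carbinol carrying CH2SO2Ph, both C7 epimers) | ClC/C(C)=C/C[C@H](OC(C)=O)/C(C)=C/[C@@H](O[Si](CC)(CC)CC)C(O)CS(=O)(=O)c1ccccc1
F6 | step 12 | β-keto sulfone (C7 ketone, C8 carrying SO2Ph) | ClC/C(C)=C/C[C@H](OC(C)=O)/C(C)=C/[C@@H](O[Si](CC)(CC)CC)C(=O)CS(=O)(=O)c1ccccc1
F7 | step 12 | 8-(phenylsulfonyl) derivative of 21 (both C8 epimers) | O=C1C(S(=O)(=O)c2ccccc2)C/C(C)=C/C[C@H](OC(C)=O)/C(C)=C/[C@H]1O[Si](CC)(CC)CC
F8 | step 17 | (1R,10R)-1,10-epoxide of 21 | O=C1CC[C@@]2(C)O[C@@H]2C[C@H](OC(C)=O)/C(C)=C/[C@H]1O[Si](CC)(CC)CC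
F9 | step 17 | (1R,10R)-1,10-epoxide of 22 | O=C1CC[C@@]2(C)O[C@@H]2C[C@H](OC(C)=O)/C(C)=C/[C@H]1O
F10 | step 17 | (1R,10R)-1,10-epoxide of 24 | O=C1CC[C@@]2(C)O[C@@H]2C[C@H](OC(C)=O)/C(C)=C/[C@H]1OC(=O)C(=C)P(=O)(OCC)OCC
F11 | step 17 | (1R,10R)-1,10-epoxide of carbanion 25 (tetrabutylammonium salt) | O=C1CC[C@@]2(C)O[C@@H]2C[C@H](OC(C)=O)/C(C)=C/[C@H]1OC(=O)[C-](COC(C)=O)P(=O)(OCC)OCC.CCCC[N+](CCCC)(CCCC)CCCC
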